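Weigh the starting material left in millimolar, not in percent, before trusting any integration of this chain.

| setting | blue | amber | violet | north-east | south-west | south-east | south | north-west |
|---|---|---|---|---|---|---|---|---|
| starting material | 4.7 mM | 14 mM | 23 mM | 6.0 mM | 8.0 mM | 12 mM | 20 mM | 30 mM |
| reagent | 40 mM (fed, over 2.5 min) | 40 mM (fed, over 2.5 min) | 40 mM (fed, over 2.5 min) | 40.0 mM (fed, over 2.5 min) | 40.0 mM (fed, over 2.5 min) | 40.0 mM (fed, over 2.5 min) | 40.0 mM (fed, over 2.5 min) | 40.0 mM (fed, over 2.5 min) |
| initiator | 1 mM | 1 mM | 1 mM | 1.0 mM | 1.0 mM | 1.0 mM | 1.0 mM | 1.0 mM |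
| remark | run made earlier | run made earlier | run made earlier |  |  |  |  |  |
| time |  |  |  | 30 min | 30 min | 30 min | 30 min | 30 min |

| run | time / min | target / % | starting material / % |
|---|---|---|---|
| blue | 1.50 | 44.3 | 55.9 |
| blue | 3.00 | 67.4 | 31.6 |
| blue | 6.00 | 88.6 | 11.3 |
| blue | 12.0 | 98.8 | 2.0 |
| blue | 20.0 | 100.3 | 0.4 |
| amber | 1.50 | 37.0 | 63.0 |
| amber | 3.00 | 57.5 | 43.2 |
| amber | 6.00 | 76.7 | 25.2 |
| amber | 12.0 | 88.1 | 12.2 |
| amber | 20.0 | 91.0 | 9.5 |
| violet | 4.00 | 62.5 | 37.0 |
| violet | 8.00 | 79.5 | 20.9 |
| violet | 12.0 | 85.2 | 15.4 |
| violet | 15.0 | 87.5 | 12.0 |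
| violet | 20.0 | 89.7 | 11.1 |

(scatter of a reading: 0.5 percentage points)

- [target] at the end for north-east, south-west, south-east, south, north-west, in this order
- the shape of the row from first to last (falls, then rises / falls all the way / rises all the way / rises, then falls / hardly changes)

I began with the ladder of times the amber run shows. Its first reading, taken as first-order decay, gave an early half-life of about 2.25 min for the starting material, close to the 2.5 min of feeding. Between 12.0 min and 20.0 min the half-life read from amber had stretched to about 22.2 min, longer than the 10.0 min between that last reading and the time asked of the new flasks. So I took the amber and violet flasks at 20.0 min as nearly stopped. Target and starting material summed to about the charge, 101% in amber at 20.0 min, so I counted what was not left as target.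

Then I followed one molecule of starting material. It can meet an initiating radical, a route capped in millimolar by the 2.00 mM of radicals that the initiator can give. Or it can meet the second chain carrier, a route I assumed to be pseudo-first-order, taking the same share of each extra millimolar charged. So I expected the amount left to be a straight line in the charge, and its slope is the survival share, the extra starting material left per extra millimolar charged:

s = (left in violet − left in amber) / (charge difference) = 0.136

threshold charge = amber charge − amber left / s = 4.21 mM

c(target) = c(starting material charged) − s × (c(starting material charged) − threshold)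

The blue run, charged with 4.7 mM and with 0.0188 mM left at 20.0 min, stood near that threshold. These readings carry their scatter, and the line gave me:

5.76 mM, 7.49 mM, 10.9 mM, 17.9 mM, 26.5 mM

The forecast said 5.9 mM, 7.75 mM, 11.2 mM, 18.3 mM, 27 mM, shape rises all the way, from a “roughly constant fractional limit at high charge”. At north-west it stood above my line.

The flasks gave 5.85 mM, 7.61 mM, 11.1 mM, 18.2 mM, 27.0 mM, shape rises all the way.

    reagent ⇌ dormant form (K = 0.270, k = 0.0850 s⁻¹)
    starting material + second chain carrier → by-product + first chain carrier (k = 23000 M⁻¹ s⁻¹)
    starting material + initiating radical → capped initiator + first chain carrier (k = 1.80 × 10⁶ M⁻¹ s⁻¹)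
    reagent + first chain carrier ⇌ target + second chain carrier (K = 0.590, k = 41000 M⁻¹ s⁻¹)
    initiator → 2 initiating radical (k = 0.00450 s⁻¹)
    2 second chain carrier → ended chains (k = 1.00 × 10⁸ M⁻¹ s⁻¹)

In north-east at 1.24 min, starting material used second chain carrier 2.4 times as fast as the ending of chains did, and 4.7 times as fast at 30.0 min. For south-east the line put 1.06 mM of starting material left, and the flask held 7.2% of its charge, 0.864 mM.

The numbers in the tables stem from a simulated flask for substances that don't exist.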